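The left-handed product is what to watch in a repeat of these flasks, but it is easiest to reckon through the left-handed substrate beside it, since the two add to 50.0% of the substrates charged at the last green reading and to 49.8% at the last teal one, so what that hand loses appears as product.

in all of them: left-handed substrate 14 mM; right-handed substrate 14 mM

|  | partner | protic impurity | temperature | remark | time |
|---|---|---|---|---|---|
| green | 42 mM | 2.2 mM | 20 °C | run made earlier |  |
| teal | 42 mM | 9.1 mM | 40 °C | run made earlier |  |
| Monday's | 42.0 mM | 12.0 mM | 55 °C |  | 40 h |
| Sunday's | 42.0 mM | 2.80 mM | 25 °C |  | 40 h |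

| run | time / h | left-handed product / % | left-handed substrate / % |
|---|---|---|---|
| green | 6.00 | 1.2 | 48.6 |
| green | 12.0 | 2.9 | 47.7 |
| green | 15.0 | 3.6 | 46.1 |
| green | 25.0 | 4.6 | 45.5 |
| green | 30.0 | 5.5 | 44.5 |
| teal | 1.33 | 2.2 | 47.3 |
| teal | 4.00 | 5.6 | 45.0 |
| teal | 6.00 | 8.1 | 42.6 |
| teal | 10.0 | 10.5 | 39.4 |
| teal | 15.0 | 13.5 | 36.3 |

(scatter of a reading: 0.5 percentage points)

- partner is single-handed; left-handed substrate and right-handed substrate are mirror images of each other, charged as a racemate, each of them at the stated concentration
- the analysis behind the earlier runs scatters by 0.5 percentage points, standard deviation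
- the handed part of partner does not stay in what it makes, so the products of the two hands are mirror images too

- the flask that ends with the higher amount of left-handed product, in percent of the left-handed substrate and right-handed substrate together charged, or "neither" when 2 percentage points or less lies between them (Monday's / Sunday's / neither)
- final left-handed product, as a percentage of the left-handed substrate and right-handed substrate together charged, in Monday's
- final left-handed product, as a percentage of the left-handed substrate and right-handed substrate together charged, in Sunday's

What do you carry from flask to flask? I carry the fraction left of the charged left-handed substrate, which in the teal run at 15.0 h is 72.6%, and from it 0.320, the exposure, meaning the logarithm of one over the fraction left, the integrated pseudo-first-order rate constant.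

Does exposure grow steadily? In the green run it goes from 0.0812 at 15.0 h to 0.117 at 30.0 h, so doubling the time multiplies it by 1.43, short of doubling, and with a scatter of 0.5 percentage points on each reading that factor is itself a reading.

And heating? At the same 15.0 h, the teal exposure stands 3.94 times the green one for the step from 20 °C to 40 °C.

But impurity rose in that step too, so isn't this factor mixed? It is, by 4.14 in impurity, and the two runs cannot part them, so I use it as a joint step, given that Monday's holds 4.29 times the impurity of Sunday's.

Your figures? Taking an even factor per degree, Sunday's lies 0.250 of a step above green, which gives exposure 0.191 and 8.69% of left-handed product, and Monday's lies 0.750 of a step above teal, which gives 1.49 and 38.7%.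

The forecast, holding that “the impurity behaves as a stoichiometric reactant being consumed”, names Monday's with 26% there and 7.2% in Sunday's, so its Monday's figure is lower than mine.

The flask gives Monday's, with 34.0% in Monday's and 9.57% in Sunday's.

    partner + left-handed substrate → left-handed product (k = 7.62 × 10⁻⁵ L mol⁻¹ s⁻¹, Ea = 79.0 kJ mol⁻¹)
    partner + right-handed substrate → right-handed product (k = 2.96 × 10⁻⁵ L mol⁻¹ s⁻¹, Ea = 74.0 kJ mol⁻¹)
    partner ⇌ dormant form (K = 0.665, k = 1.29 × 10⁻⁵ s⁻¹, Ea = 108 kJ mol⁻¹, ΔH = −31.0 kJ mol⁻¹)
    partner + protic impurity → quenched reagent (k = 0.00520 L mol⁻¹ s⁻¹, Ea = 67.0 kJ mol⁻¹)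
    2 partner → homo dimer (k = 1.02 × 10⁻⁴ L mol⁻¹ s⁻¹, Ea = 58.0 kJ mol⁻¹)
    (constants at 25 °C)

As exposure, Sunday's 81% left is 0.211 against my 0.191, and Monday's 32% left is 1.14 against my 1.49, with partner in Monday's at 3.5% of its charge after 40.0 h. The repeat of Sunday's at 40 °C shares the temperature of the teal run but holds 2.80 mM of impurity against the teal run's 9.1 mM, so carrying the teal exposure by the time factor, which gives 0.534, a fraction left of 58.6% and 20.7% of product, leaves that difference in impurity uncounted; that flask stands at 51% left, exposure 0.682, with 24.7% of left-handed product.

(The data stem from a simulated flask from invented constants; scatter was added.)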